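**Analysis of the target**

Compound 18 is a 2,3-trans flavanonol 3-methyl ether: a chroman-4-one (rings A and C) with a 3-hydroxy-4,5-dimethoxyphenyl group (ring B) at C2 and a methoxy group at C3. Ring A is a 1,2,3,5-tetraoxygenated benzene carrying three different oxygen functions in a fixed order (O1 at C8a, the free catechol at C5/C6, the methyl ether at C7), so its substitution pattern must be built in regiospecifically. The only stereocentres are the adjacent C2 and C3, both R, with aryl and methoxy trans (diequatorial), which is also the more stable relative arrangement. The α-alkoxy ketone with a benzylic aryl ether at C2 opens by retro-oxa-Michael reaction under base, which would epimerise C3 and racemise C2. The 5,6-catechol is readily oxidised to an ortho-quinone, and ring B is electron-rich. The difficulty lies in the oxygen pattern (four methyl ethers, one of them aliphatic, beside three free phenols) and in setting two contiguous centres with no resident stereocentre. The methylation pattern therefore has to come from the building blocks, and the protecting groups have to leave under neutral conditions at the end. The strategy rests on one feature: O1–C8a–C4a–C4 is the skeleton of an ortho-quinone methide (a 1-oxadiene), and C2–C3 with its trans substituents is the image of an (E)-alkene, so ring C is a formal [4+2] adduct.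

**Retrosynthetic reasoning**

18 from 17. The three phenols are released last from ketone 17 by hydrogenolysis of one benzyl ether (ring B) and one diphenylmethylene ketal (ring A catechol). Both are cleaved without acid or base, so the trans-2,3 arrangement and the catechol are not put at risk, and the four methyl ethers stay.

17 from 16. The C4 carbonyl is taken back to the C4 methyl ether of 16. C4 is held at the alcohol oxidation level until all basic steps are over; the forward step is a single benzylic oxidation that also merges the two C4 epimers.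

16 from 15 from 14. The C3 methoxy group is traced to the alcohol 15 and this to the C3–B bond of boronate 14. Boron is used as a stand-in for oxygen for a reason of regiochemistry: an enol ether as the two-carbon partner would place its donor oxygen at C2 and give the 2-alkoxy-3-aryl isomer. A boryl group is electronically quiet, lets the aryl group decide the regiochemistry, and is exchanged for oxygen with retention. Methylation is placed at the stage of 15, where no enolisable ketone is present.

14 from 6, 10 and 11. This is the strategic cut: O1–C2 and C3–C4 are broken together, which removes ring C and both stereocentres at once. What remains are the salicylaldehyde 6 (ring A plus C4), trimethyl orthoformate 11 (the C4 methoxy group) and the (E)-styrylboronate 10 (ring B plus C2 and C3). The forward reaction has to generate the methoxy-substituted ortho-quinone methide from 6 and 11 under a chiral acid, add it across 10 with the aryl-bearing carbon bonding to oxygen, and select one alkene face. The cut is made here because it is the only one that divides the molecule into its two aromatic halves while tying the trans relationship to alkene geometry.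

6 from 2 from 1. The phenol oxygen that becomes O1 is introduced ortho to the aldehyde of 2 by directed metalation, which keeps the regiochemistry defined by commercial catechol aldehyde 1. Electrophilic formylation of a phenol would not distinguish the two ortho positions. Because this step uses an organolithium base, the catechol is masked as a diphenylmethylene ketal (2) and not as two benzyl ethers, whose benzylic C–H bonds could be metalated; the ketal still leaves by hydrogenolysis.

10 from 8 from 7. The alkene of 10 is cut at C=C back to aldehyde 8 (a one-step boron–Wittig olefination), and 8 is the benzyl ether of commercial phenol 7.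

**Alternatives that were turned down**

Alternative 1: The disconnection is at C2–C3 and at the C3–O(methyl) bond, giving an open chain from diazoketone A2 (ring A with C4 and C3), methanol A4 and aldehyde A3 (ring B with C2). In the forward step Rh2(OAc)4 (divalent rhodium) converts A2 into a carbene, A4 adds to give an oxonium ylide, and a chiral phosphoric acid guides its aldol addition to A3, giving the syn aldol A1. Desilylation and an invertive O1–C2 closure would follow.
- For: it is highly convergent, C4 is a ketone from the start and the C3 methoxy group is installed as such. On oxidation-state and functional-group economy it is stronger than the chosen route, which needs a boron-to-oxygen exchange, a methylation and a C4 oxidation.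
- Against: the ylide of an acceptor-only diazoketone is short-lived and tends to collapse by 1,2-proton shift to the plain O–H insertion product unless the electrophile is very reactive, and A3 is an electron-rich, deactivated aldehyde. The ketone of A2 is flanked by two ortho oxygens and crowded. No ring is formed, so trans-18 would depend on a clean SN2 closure at a carbinol bearing a trialkoxyphenyl group, which ionises easily, in a β-hydroxy ketone prone to retro-aldol cleavage.
- Comparison: the chosen strategy closes ring C and sets both centres in one event, so the relative configuration follows from alkene geometry and not from a later substitution.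

Alternative 2: The disconnection is at C3–C4, back to dialdehyde A6, in which the ring A aldehyde is the acyl-anion precursor and the α-aryloxy-α-aryl acetaldehyde is the acceptor. A chiral triazolylidene would form the Breslow intermediate at the aryl aldehyde and attack the aliphatic aldehyde, which racemises through its enol, so that a dynamic kinetic resolution gives A5 with ring C closed.
- For: C4 and C3 arrive at their final oxidation levels, the step is metal-free, and only O-methylation and deprotection remain. In steps after the key step it is at least as good as the chosen route.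
- Against: the carbene must choose the hindered, electron-rich, doubly ortho-substituted aryl aldehyde over the unhindered aliphatic one; the wrong choice leads to the isomeric 4-hydroxychroman-3-one. An aldehyde with an α-aryloxy group is also a typical substrate for carbene-induced loss of the α-leaving group, which here would expel the ring A phenoxide. A6 is enolisable, air-sensitive and several steps from a salicylaldehyde. The 3-hydroxyl of A5 would have to be methylated on a base-sensitive flavanonol.
- Comparison: the chosen strategy uses stable partners and keeps C4 at the ether level through all basic steps.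

Alternative 3: The disconnection is at C2–C3 by C–H insertion, back to diazoketone A8, in which ring B is attached as a benzyl ether to the future O1. Rh2(PTTL)4, dirhodium tetrakis[N-phthaloyl-tert-leucinate] (divalent rhodium; antipode chosen for the 2S configuration of the product), would form the carbene, which inserts into the ether O–CH2 bond to give flavanone A7.
- For: the precursor is short to make, ring C closes at the ketone level, and the C–H bond is activated by the ether oxygen and the donor aryl group. On brevity up to the key step it is stronger than the chosen route.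
- Against: only C2 is set. The C3 oxygen would have to be introduced by enolate or enol oxidation of a flavanone that ring-opens under base, followed by methylation, so two sensitive steps are added and C2 is endangered. Acceptor-only diazoketone carbenes are the least selective class. The ether oxygen is placed to form a five-membered oxonium ylide, and a 1,2-benzyl shift to a 2-benzylbenzofuran-3-one, or addition to the electron-rich ring B, can compete with six-membered insertion.
- Comparison: the chosen strategy brings the C3 heteroatom in with the cycloaddition and fixes C2 and C3 together.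

Key step: step 5

Assumption: the sense of induction of the chiral acid in step 5 cannot be predicted with confidence for this new cycloaddition. The catalyst enantiomer to be used is the one that favours the chroman drawn.

**Route**

Step 1
Reactants: 1 2,3-dihydroxy-4-methoxybenzaldehyde
Product: 2 7-methoxy-2,2-diphenyl-1,3-benzodioxole-4-carbaldehyde
Conditions: Ph2CCl2 (1.3 equiv), Ph2O, 170 °C, N2 sweep
Reagents that add atoms: dichlorodiphenylmethane, ClC(Cl)(c1ccccc1)c1ccccc1
Why: Diphenylmethylene ketal formation: the two adjacent phenols displace both chlorides with loss of HCl, while the aldehyde and the methyl ether do not react. The ketal has no acidic benzylic C–H, which the next step requires.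

Step 2
Reactants: 2 7-methoxy-2,2-diphenyl-1,3-benzodioxole-4-carbaldehyde
Product: 6 5-hydroxy-7-methoxy-2,2-diphenyl-1,3-benzodioxole-4-carbaldehyde, via lithium α-amino alkoxide 3 (not isolated), via ortho-lithiated α-amino alkoxide 4 (not isolated), via aryl dimethyl boronate 5 (not isolated)
Conditions: LiN(Me)CH2CH2NMe2 (from the amine and n-BuLi), THF, −20 °C; n-BuLi (3 equiv), −20 °C; B(OMe)3, −78 °C → rt; Me3NO (anhydrous, excess), rt → 50 °C; 1 M HCl work-up
Reagents that add atoms: trimethylamine N-oxide, C[N+](C)(C)[O-]
Why: Comins-type directed ortho-metalation: the α-amino alkoxide 3 masks the aldehyde and its chelating diamine arm directs n-BuLi to the only adjacent ring C–H (C5), not to C6 beside the methoxy group. Borylation and oxygen transfer from the N-oxide (1,2-aryl shift from boron to oxygen) give the phenol without peroxide, so the electron-rich salicylaldehyde is not exposed to Dakin oxidation.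

Step 3
Reactants: 7 3-hydroxy-4,5-dimethoxybenzaldehyde
Product: 8 3-(benzyloxy)-4,5-dimethoxybenzaldehyde
Conditions: BnBr, K2CO3, DMF, 60 °C
Reagents that add atoms: benzyl bromide, BrCc1ccccc1
Why: Williamson ether synthesis on the only phenol.

Step 4
Reactants: 8 3-(benzyloxy)-4,5-dimethoxybenzaldehyde
Product: 10 (E)-2-[3-(benzyloxy)-4,5-dimethoxystyryl]-4,4,5,5-tetramethyl-1,3,2-dioxaborolane, via β-lithiooxy gem-diboronate 9 (not isolated)
Conditions: CH2(Bpin)2, lithium 2,2,6,6-tetramethylpiperidide (from the amine and n-BuLi), THF, 0 °C; then 8, −78 °C → rt; H2O work-up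
Reagents that add atoms: bis(4,4,5,5-tetramethyl-1,3,2-dioxaborolan-2-yl)methane, CC1(C)OB(CB2OC(C)(C)C(C)(C)O2)OC1(C)C
Why: Boron–Wittig olefination: the lithiated gem-diboronate adds to the aldehyde to give 9, and syn elimination of boron and oxygen gives the alkenylboronate. With an aryl aldehyde the (E)-isomer should dominate, because the aryl group and the remaining boryl group avoid each other in the elimination.

Step 5
Reactants: 6 5-hydroxy-7-methoxy-2,2-diphenyl-1,3-benzodioxole-4-carbaldehyde, 11 trimethyl orthoformate, 10 (E)-2-[3-(benzyloxy)-4,5-dimethoxystyryl]-4,4,5,5-tetramethyl-1,3,2-dioxaborolane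
Product: 14 (2S,3S,4RS)-2-[3-(benzyloxy)-4,5-dimethoxyphenyl]-5,6-(diphenylmethylenedioxy)-4,7-dimethoxy-3-(4,4,5,5-tetramethyl-1,3,2-dioxaborolan-2-yl)chroman, via dimethyl acetal 12 (not isolated), via methoxy ortho-quinone methide 13 (not isolated)
Conditions: 3,3'-bis(2,4,6-triisopropylphenyl)-1,1'-binaphthalene-2,2'-diyl N-triflylphosphoramide (10 mol%, of the handedness that delivers (2S,3S)-14), 11 (2 equiv), 5 Å MS, toluene, rt; then 10 (1.5 equiv), −40 → 0 °C
Reagents that add atoms: none
Why: Proposed new method: the acid exchanges the aldehyde of 6 with 11 to give acetal 12 and ionises it to the 2-hydroxyaryl oxocarbenium ion, the O-protonated form of quinone methide 13, held as a hydrogen-bonded ion pair by the chiral phosphoramide anion; the closest known reactions are the acid-promoted coupling of salicylaldehydes, orthoformates and styrenes to 4-alkoxy-2-arylchromans and chiral phosphoric acid-catalysed [4+2] cycloadditions of ortho-quinone methides with styrenes, and neither has been run with an alkenylboronate. The oxadiene O=C8a–C4a=C4 of 13 adds across the alkene of 10 in an inverse-electron-demand hetero-Diels–Alder reaction, closing ring C by an asynchronous [4+2] closure in which the C3–C4 bond runs ahead of the O1–C2 bond. The regiochemistry follows from charge: attack by the boron-bearing carbon leaves the developing cation on the benzylic carbon, where the para-methoxy group of ring B stabilises it, and the phenol oxygen closes onto that carbon. C2 and C3 should come out trans because the addition is suprafacial on the (E)-alkene, and the same diequatorial arrangement is the more stable one if the closure becomes stepwise. The absolute configuration at C3, and through the alkene geometry at C2, is set by the catalyst anion, which binds the phenolic O–H and the oxocarbenium ion and whose 3,3'-aryl groups define the pocket in which one face of the alkene approaches. C4 forms as both epimers, which does not matter because it becomes the carbonyl carbon. The step needs ring closure to be faster than loss of boron from the β-boryl benzylic cation; the pinacol ester (weakly Lewis acidic, slow to form ate complexes), the non-nucleophilic counter-anion, removal of methanol by the sieves and the low temperature are chosen to secure this.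

Step 6
Reactants: 14 (2S,3S,4RS)-2-[3-(benzyloxy)-4,5-dimethoxyphenyl]-5,6-(diphenylmethylenedioxy)-4,7-dimethoxy-3-(4,4,5,5-tetramethyl-1,3,2-dioxaborolan-2-yl)chroman
Product: 15 (2R,3S,4RS)-2-[3-(benzyloxy)-4,5-dimethoxyphenyl]-5,6-(diphenylmethylenedioxy)-4,7-dimethoxychroman-3-ol
Conditions: NaBO3·4H2O, THF/H2O (1:1), rt
Reagents that add atoms: sodium perborate tetrahydrate, NaBO3·4H2O (Na2[B2(O2)2(OH)4]·6H2O), [Na+].[Na+].O[B-]1(O)OO[B-](O)(O)OO1
Why: Oxidation of a secondary alkylboronate: the peroxide adds to boron and C3 migrates to oxygen with retention, so the hydroxyl takes the place of boron, trans to the aryl group (the descriptors change only because the priorities change). The near-neutral reagent limits β-elimination of the β-alkoxy boronate.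

Step 7
Reactants: 15 (2R,3S,4RS)-2-[3-(benzyloxy)-4,5-dimethoxyphenyl]-5,6-(diphenylmethylenedioxy)-4,7-dimethoxychroman-3-ol
Product: 16 (2R,3S,4RS)-2-[3-(benzyloxy)-4,5-dimethoxyphenyl]-5,6-(diphenylmethylenedioxy)-3,4,7-trimethoxychroman
Conditions: NaH, MeI, THF, 0 °C → rt
Reagents that add atoms: methyl iodide, CI
Why: Williamson methylation of the only free hydroxyl. It is done before C4 is a ketone, because the alkoxide of a 3-hydroxyflavanone would epimerise or open ring C.

Step 8
Reactants: 16 (2R,3S,4RS)-2-[3-(benzyloxy)-4,5-dimethoxyphenyl]-5,6-(diphenylmethylenedioxy)-3,4,7-trimethoxychroman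
Product: 17 (2R,3R)-2-[3-(benzyloxy)-4,5-dimethoxyphenyl]-5,6-(diphenylmethylenedioxy)-3,7-dimethoxychroman-4-one
Conditions: DDQ (2.5 equiv), CH2Cl2/H2O (10:1), rt
Reagents that add atoms: water, O
Why: DDQ oxidation of an electron-rich benzylic ether, the reaction type of oxidative 4-methoxybenzyl ether cleavage: hydride abstraction from C4–H gives an oxocarbenium ion stabilised by O1, the C5 oxygen and the C7 methoxy group, water adds, and the hemiketal loses methanol. Both C4 epimers converge on one ketone. C2–H is less activated (aryl ether oxygen, flanked para-methoxy group) and is deactivated once the ketone is in place.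

Step 9
Reactants: 17 (2R,3R)-2-[3-(benzyloxy)-4,5-dimethoxyphenyl]-5,6-(diphenylmethylenedioxy)-3,7-dimethoxychroman-4-one
Product: 18 (2R,3R)-5,6-dihydroxy-2-(3-hydroxy-4,5-dimethoxyphenyl)-3,7-dimethoxychroman-4-one
Conditions: H2 (1 atm), Pd(OH)2/C, THF/MeOH, rt; work-up under argon
Reagents that add atoms: none
Why: Hydrogenolysis of the benzyl ether and the diphenylmethylene ketal under neutral conditions, which should leave the trans-2,3 arrangement and the methyl ethers untouched. The reaction is stopped after uptake of three equivalents of hydrogen.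

**Compound list**

1 | 2,3-dihydroxy-4-methoxybenzaldehyde | COc1ccc(C=O)c(O)c1O | starting material
2 | 7-methoxy-2,2-diphenyl-1,3-benzodioxole-4-carbaldehyde | COc1ccc(C=O)c2OC(c3ccccc3)(c3ccccc3)Oc12 | intermediate
3 | lithium {[2-(dimethylamino)ethyl](methyl)amino}(7-methoxy-2,2-diphenyl-1,3-benzodioxol-4-yl)methanolate | COc1ccc(C(O[Li])N(C)CCN(C)C)c2OC(c3ccccc3)(c3ccccc3)Oc12 | intermediate
4 | 5-lithio derivative of 3 (lithiated ortho to the amino alkoxide) | COc1cc([Li])c(C(O[Li])N(C)CCN(C)C)c2OC(c3ccccc3)(c3ccccc3)Oc12 | intermediate
5 | 5-(dimethoxyboryl) derivative of 3 | COc1cc(B(OC)OC)c(C(O[Li])N(C)CCN(C)C)c2OC(c3ccccc3)(c3ccccc3)Oc12 | intermediate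
6 | 5-hydroxy-7-methoxy-2,2-diphenyl-1,3-benzodioxole-4-carbaldehyde | COc1cc(O)c(C=O)c2OC(c3ccccc3)(c3ccccc3)Oc12 | intermediate
7 | 3-hydroxy-4,5-dimethoxybenzaldehyde | COc1cc(C=O)cc(O)c1OC | starting material
8 | 3-(benzyloxy)-4,5-dimethoxybenzaldehyde | COc1cc(C=O)cc(OCc2ccccc2)c1OC | intermediate
9 | lithium 1-[3-(benzyloxy)-4,5-dimethoxyphenyl]-2,2-bis(4,4,5,5-tetramethyl-1,3,2-dioxaborolan-2-yl)ethan-1-olate | COc1cc(C(O[Li])C(B2OC(C)(C)C(C)(C)O2)B2OC(C)(C)C(C)(C)O2)cc(OCc2ccccc2)c1OC | intermediate
10 | (E)-2-[3-(benzyloxy)-4,5-dimethoxystyryl]-4,4,5,5-tetramethyl-1,3,2-dioxaborolane | COc1cc(/C=C/B2OC(C)(C)C(C)(C)O2)cc(OCc2ccccc2)c1OC | intermediate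
11 | trimethyl orthoformate | COC(OC)OC | starting material
12 | 4-(dimethoxymethyl)-7-methoxy-2,2-diphenyl-1,3-benzodioxol-5-ol | COc1cc(O)c(C(OC)OC)c2OC(c3ccccc3)(c3ccccc3)Oc12 | intermediate
13 | 7-methoxy-4-(methoxymethylidene)-2,2-diphenyl-1,3-benzodioxol-5(4H)-one (reacts as its O-protonated ion pair with the catalyst anion) | COC=C1C(=O)C=C(OC)C2=C1OC(c1ccccc1)(c1ccccc1)O2 | intermediate
14 | (2S,3S,4RS)-2-[3-(benzyloxy)-4,5-dimethoxyphenyl]-5,6-(diphenylmethylenedioxy)-4,7-dimethoxy-3-(4,4,5,5-tetramethyl-1,3,2-dioxaborolan-2-yl)chroman | COc1cc2c(c3OC(c4ccccc4)(c4ccccc4)Oc13)C(OC)[C@H](B1OC(C)(C)C(C)(C)O1)[C@@H](c1cc(OCc3ccccc3)c(OC)c(OC)c1)O2 | intermediate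
15 | (2R,3S,4RS)-2-[3-(benzyloxy)-4,5-dimethoxyphenyl]-5,6-(diphenylmethylenedioxy)-4,7-dimethoxychroman-3-ol | COc1cc2c(c3OC(c4ccccc4)(c4ccccc4)Oc13)C(OC)[C@H](O)[C@@H](c1cc(OCc3ccccc3)c(OC)c(OC)c1)O2 | intermediate
16 | (2R,3S,4RS)-2-[3-(benzyloxy)-4,5-dimethoxyphenyl]-5,6-(diphenylmethylenedioxy)-3,4,7-trimethoxychroman | COc1cc2c(c3OC(c4ccccc4)(c4ccccc4)Oc13)C(OC)[C@H](OC)[C@@H](c1cc(OCc3ccccc3)c(OC)c(OC)c1)O2 | intermediate
17 | (2R,3R)-2-[3-(benzyloxy)-4,5-dimethoxyphenyl]-5,6-(diphenylmethylenedioxy)-3,7-dimethoxychroman-4-one | COc1cc2c(c3OC(c4ccccc4)(c4ccccc4)Oc13)C(=O)[C@H](OC)[C@@H](c1cc(OCc3ccccc3)c(OC)c(OC)c1)O2 | intermediate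
18 | (2R,3R)-5,6-dihydroxy-2-(3-hydroxy-4,5-dimethoxyphenyl)-3,7-dimethoxychroman-4-one | COc1cc2c(c(O)c1O)C(=O)[C@H](OC)[C@@H](c1cc(O)c(OC)c(OC)c1)O2 | target

**Step count and least certain steps**

Total step count: 9. Longest linear sequence: 7 steps (1 → 2 → 6 → 14 → 15 → 16 → 17 → 18; the ring B branch 7 → 8 → 10 → 14 is equally long).

Step 5 (key step, new method). Three things may go wrong:
- Loss of boron. The β-boryl benzylic cation can lose boron before ring closure, giving a Petasis-like alkenyl transfer in place of a cycloaddition. The product can also re-ionise at C4 under acid and eliminate boron to a 2H-chromene.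
- Low reactivity. The boryl group lowers the nucleophilicity of the alkene, the oxocarbenium ion is highly stabilised by three oxygens, and the 4-methoxy group of ring B is flanked and partly twisted.
- Poor facial selection on the alkene. The anion sits on the heterodiene, not on the alkene. Because C4 is erased later, only the alkene face counts; C4 epimers carrying opposite C2/C3 sense would lower the enantiomeric purity of 18.

The fallback uses known chemistry and sets out from 6 and 8. Aldehyde 6 is protected (MOMCl, iPr2NEt) as 7-methoxy-5-(methoxymethoxy)-2,2-diphenyl-1,3-benzodioxole-4-carbaldehyde F1. MeMgBr gives 1-[7-methoxy-5-(methoxymethoxy)-2,2-diphenyl-1,3-benzodioxol-4-yl]ethanol F2, and Dess–Martin oxidation gives 1-[7-methoxy-5-(methoxymethoxy)-2,2-diphenyl-1,3-benzodioxol-4-yl]ethanone F3. Claisen–Schmidt condensation of F3 with 8 (KOH, EtOH) gives (E)-3-[3-(benzyloxy)-4,5-dimethoxyphenyl]-1-[7-methoxy-5-(methoxymethoxy)-2,2-diphenyl-1,3-benzodioxol-4-yl]prop-2-en-1-one F4. Juliá–Colonna epoxidation (poly-L-leucine, urea–H2O2, DBU, THF; the D-polymer if the sense is opposite) gives {(2R,3S)-3-[3-(benzyloxy)-4,5-dimethoxyphenyl]oxiran-2-yl}[7-methoxy-5-(methoxymethoxy)-2,2-diphenyl-1,3-benzodioxol-4-yl]methanone F5. HCl in MeOH removes the methoxymethyl group, and the freed phenol opens the epoxide at the benzylic carbon with inversion to (2R,3R)-2-[3-(benzyloxy)-4,5-dimethoxyphenyl]-5,6-(diphenylmethylenedioxy)-3-hydroxy-7-methoxychroman-4-one F6. Methylation with MeI/Ag2O returns to the route at 17. This costs seven steps in place of steps 5 to 8.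

Step 2. Metalation may occur beside the methoxy group (C6) instead of beside the amino alkoxide, n-BuLi may add to incompletely masked aldehyde, or the oxygen transfer to boron may be incomplete. The fallback sets out from 2. Condensation with tert-butylamine gives (E)-N-tert-butyl-1-(7-methoxy-2,2-diphenyl-1,3-benzodioxol-4-yl)methanimine F7. Imine-directed ortho C–H borylation ([Ir(OMe)(cod)]2, 8-aminoquinoline, B2pin2) gives (E)-N-tert-butyl-1-[7-methoxy-2,2-diphenyl-5-(4,4,5,5-tetramethyl-1,3,2-dioxaborolan-2-yl)-1,3-benzodioxol-4-yl]methanimine F8. Oxidation of the C–B bond with Me3NO and mild acidic hydrolysis of the imine return to the route at 6.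

Step 8. Hydride abstraction may be slow for the C4 epimer whose C4–H lies near the plane of ring A, and forcing conditions could bring oxidation at C2–H, attack on the benzyl ether or dehydrogenation towards the flavone. The fallback sets out from 16. Acid-catalysed solvolysis of the benzylic methyl ether (TsOH, THF/H2O) gives (2R,3S,4RS)-2-[3-(benzyloxy)-4,5-dimethoxyphenyl]-5,6-(diphenylmethylenedioxy)-3,7-dimethoxychroman-4-ol F9, and Dess–Martin oxidation returns to the route at 17.

Step 9. The ketal is hydrogenolysed more slowly than the benzyl ether, so prolonged exposure may reduce the C4 carbonyl or open the benzylic C2–O1 bond, and the freed catechol may oxidise in air. The fallback sets out from 17 and replaces reduction by Lewis-acid cleavage: BCl3 with pentamethylbenzene as cation scavenger in CH2Cl2 at −78 °C removes both the benzyl group and the ketal and arrives directly at 18; no new compound arises on this way (F0).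

**Further compounds**

F1 | step 5 | 7-methoxy-5-(methoxymethoxy)-2,2-diphenyl-1,3-benzodioxole-4-carbaldehyde | COCOc1cc(OC)c2OC(c3ccccc3)(c3ccccc3)Oc2c1C=O
F2 | step 5 | 1-[7-methoxy-5-(methoxymethoxy)-2,2-diphenyl-1,3-benzodioxol-4-yl]ethanol | COCOc1cc(OC)c2OC(c3ccccc3)(c3ccccc3)Oc2c1C(C)O
F3 | step 5 | 1-[7-methoxy-5-(methoxymethoxy)-2,2-diphenyl-1,3-benzodioxol-4-yl]ethanone | COCOc1cc(OC)c2OC(c3ccccc3)(c3ccccc3)Oc2c1C(C)=O
F4 | step 5 | (E)-3-[3-(benzyloxy)-4,5-dimethoxyphenyl]-1-[7-methoxy-5-(methoxymethoxy)-2,2-diphenyl-1,3-benzodioxol-4-yl]prop-2-en-1-one | COCOc1cc(OC)c2OC(c3ccccc3)(c3ccccc3)Oc2c1C(=O)/C=C/c1cc(OC)c(OC)c(OCc2ccccc2)c1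
F5 | step 5 | {(2R,3S)-3-[3-(benzyloxy)-4,5-dimethoxyphenyl]oxiran-2-yl}[7-methoxy-5-(methoxymethoxy)-2,2-diphenyl-1,3-benzodioxol-4-yl]methanone | COCOc1cc(OC)c2OC(c3ccccc3)(c3ccccc3)Oc2c1C(=O)[C@@H]1O[C@H]1c1cc(OC)c(OC)c(OCc2ccccc2)c1
F6 | step 5 | (2R,3R)-2-[3-(benzyloxy)-4,5-dimethoxyphenyl]-5,6-(diphenylmethylenedioxy)-3-hydroxy-7-methoxychroman-4-one | COc1cc2c(c3OC(c4ccccc4)(c4ccccc4)Oc13)C(=O)[C@H](O)[C@@H](c1cc(OCc3ccccc3)c(OC)c(OC)c1)O2
F7 | step 2 | (E)-N-tert-butyl-1-(7-methoxy-2,2-diphenyl-1,3-benzodioxol-4-yl)methanimine | COc1ccc(/C=N/C(C)(C)C)c2OC(c3ccccc3)(c3ccccc3)Oc12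
F8 | step 2 | (E)-N-tert-butyl-1-[7-methoxy-2,2-diphenyl-5-(4,4,5,5-tetramethyl-1,3,2-dioxaborolan-2-yl)-1,3-benzodioxol-4-yl]methanimine | COc1cc(B3OC(C)(C)C(C)(C)O3)c(/C=N/C(C)(C)C)c2OC(c3ccccc3)(c3ccccc3)Oc12
F9 | step 8 | (2R,3S,4RS)-2-[3-(benzyloxy)-4,5-dimethoxyphenyl]-5,6-(diphenylmethylenedioxy)-3,7-dimethoxychroman-4-ol | COc1cc2c(c3OC(c4ccccc4)(c4ccccc4)Oc13)C(O)[C@H](OC)[C@@H](c1cc(OCc3ccccc3)c(OC)c(OC)c1)O2
F0 | step 9 | none | none
A1 | alternative 1 | (2R,3S)-3-[3,4-dimethoxy-5-(methoxymethoxy)phenyl]-3-hydroxy-2-methoxy-1-[4-methoxy-2,3-bis(methoxymethoxy)-6-(triisopropylsilyloxy)phenyl]propan-1-one | COc1cc(O[Si](C(C)C)(C(C)C)C(C)C)c(c(OCOC)c1OCOC)C(=O)[C@H](OC)[C@H](c1cc(OCOC)c(OC)c(OC)c1)O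
A2 | alternative 1 | 2-diazo-1-[4-methoxy-2,3-bis(methoxymethoxy)-6-(triisopropylsilyloxy)phenyl]ethan-1-one | COc1cc(O[Si](C(C)C)(C(C)C)C(C)C)c(c(OCOC)c1OCOC)C(=O)C=[N+]=[N-]
A3 | alternative 1 | 3,4-dimethoxy-5-(methoxymethoxy)benzaldehyde | COCOc1cc(C=O)cc(OC)c1OC
A4 | alternative 1 | methanol | CO
A5 | alternative 2 | (2R,3R)-2-[3,4-dimethoxy-5-(methoxymethoxy)phenyl]-3-hydroxy-7-methoxy-5,6-bis(methoxymethoxy)chroman-4-one | COc1cc2c(c(OCOC)c1OCOC)C(=O)[C@H](O)[C@@H](c1cc(OCOC)c(OC)c(OC)c1)O2
A6 | alternative 2 | 2-[3,4-dimethoxy-5-(methoxymethoxy)phenyl]-2-[2-formyl-5-methoxy-3,4-bis(methoxymethoxy)phenoxy]acetaldehyde (racemic) | COc1cc(OC(C=O)c2cc(OCOC)c(OC)c(OC)c2)c(C=O)c(OCOC)c1OCOC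
A7 | alternative 3 | (2S)-2-[3-(benzyloxy)-4,5-dimethoxyphenyl]-5,6-(diphenylmethylenedioxy)-7-methoxychroman-4-one | COc1cc2c(c3OC(c4ccccc4)(c4ccccc4)Oc13)C(=O)C[C@@H](c1cc(OCc3ccccc3)c(OC)c(OC)c1)O2
A8 | alternative 3 | 2-diazo-1-[5-{[3-(benzyloxy)-4,5-dimethoxybenzyl]oxy}-7-methoxy-2,2-diphenyl-1,3-benzodioxol-4-yl]ethan-1-one | COc1cc(OCc2cc(OCc3ccccc3)c(OC)c(OC)c2)c(C(=O)C=[N+]=[N-])c2OC(c3ccccc3)(c3ccccc3)Oc12
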